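Flavan numbering is used for both units. The upper unit is the 3-deoxyflavan bonded through its C4; the lower unit is the flavan-3,4-diol bonded through its C6. With ring A on the left and O1 at the top, β points towards the viewer. The target has a 2α-aryl and a 4β-aryl group in the upper unit (2S,4S) and 2α-aryl, 3α-OH and 4α-OH in the lower unit (2R,3R,4R).

## The problem

The target is a (4→6)-linked biflavanoid: C4 of a 4',7,8-trihydroxyflavan is bonded to C6 of ring A of a 4',7,8-trihydroxyflavan-3,4-diol. It has five stereocenters in two groups, upper C2/C4 (2,4-trans) and lower C2/C3/C4 (all-cis). The groups are separated by an aryl–C bond and a benzene ring, so neither can control the other and each needs its own source of absolute configuration. The lower diol lies on the same face as the C2 aryl group, the face that OsO4 or a peracid would avoid on a flav-3-ene. Its C4–OH is benzylic, para to O7 and ortho (through C8a) to O1, so it ionizes with acid, and with base through a quinone methide once O7 is a free phenol. The obvious union, attack of lower C6 on an upper flavan-4-yl cation, needs exactly the acid that this group does not tolerate, and it leaves the C4 configuration and the C6/C5 position to the substrate. The free pyrogallol-type rings are air-sensitive, so the phenols must stay masked until a final neutral step that spares the benzylic C–O bonds. The feature that opens the plan is that upper C4 is bonded to C4a of ring A, whose neighbour C8a carries the pyran oxygen O1. The unit O1–C8a=C4a–C4 is therefore an ortho-quinone methide, C2–C3 is a two-carbon 2π partner, and the third substituent of C4 (lower C6) is an aryl carbon that can arrive as an aryl-metal at the aldehyde from which that quinone methide is made.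

## Retrosynthesis

**27 ⇒ 26 ⇒ 25.** No skeletal bond is cut. The six phenols are benzyl ethers and the lower cis-diol is a bis-silyl ether (25). Silyl groups are chosen over an acetonide because fluoride removes them without acid. They come off first (26), while O7 is still an ether and no quinone methide can form; neutral hydrogenolysis is last.

**25 ⇒ 22 + 23.** The bond between upper C2 and ring B is cut, leaving C2 as an acetal carbon in 22. A group that arrives with the 2π partner in an endo cycloaddition ends up cis to the C4 aryl group (see Alternative 2), and the target is trans. If the aryl group is instead the last group to arrive at C2, through oxocarbenium ion 24, it should enter anti to the C4 aryl group. The forward step must ionize the exocyclic C–O bond only and add the aryl group of trifluoroborate 23 on the α face.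

**22 ⇒ 13 + 16 + 18 (key).** Three bonds around upper C4 and O1 are cut at once: C4–C6(lower), C3–C4 and O1–C2. The interflavanyl bond is then made by adding aryllithium 19 to an aldehyde carbon, not by capturing a C4 cation, so the lower C4–O bond is never exposed to acid. The position on the lower ring is fixed by the bromine atom of 13. The adduct collapses to ortho-quinone methide 21, and its [4+2] cycloaddition with the chiral vinyl ether 18 closes ring C and sets C4. The precursors are one aryl bromide, a benzaldehyde (16) and a vinyl ether.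

**13 ⇒ 12 ⇒ 11.** The C6–Br bond is cut (electrophilic bromination of 12), then the two O–Si bonds. C6 is the position ortho to O7 and para to O1, so the ring itself directs the halogen.

**11 ⇒ 8.** Both C–O bonds of the diol are cut back to the C3=C4 double bond of flav-3-ene 8. OsO4 would give the diol anti to the aryl group. The Woodward sequence (iodonium anti, then acetoxonium by inversion) puts both oxygens syn to the aryl group. The three contiguous centers are thus reduced to one, C2.

**8 ⇒ 7 ⇒ 6 ⇒ 4 + 5.** The C3=C4 bond comes from dehydration of alcohol 7, and 7 from ketone 6. The C2–aryl bond of 6 is cut to chromone 4 and boronic acid 5. A catalytic asymmetric conjugate addition should set C2, the only center of the lower unit that needs an external chiral controller.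

**4 ⇒ 2 ⇒ 1; 16 ⇒ 15 ⇒ 14; 18 ⇒ 17.** Both rings A come from commercial 1,2,3-trioxygenated benzenes (acetophenone 1, aldehyde 14) by benzylation that spares the hydrogen-bonded ortho-hydroxyl. 18 is the vinyl ether of commercial alcohol 17.

## Roads not taken

**Alternative 1:** Cut only C4–C6 (the obvious, biomimetic cut). The 4-acetate A1 of alcohol 7 would be ionized by a Lewis acid and the cation captured by ring A of 12 to give 25 directly. This is shorter on paper, since 7 and 12 are both in the chosen route. It is rejected for three reasons: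
- 12 carries at its own C4 the same kind of leaving group on the same kind of ring as A1. A Lewis acid cannot tell them apart, so self-condensation and epimerization at lower C4 would compete.
- The 3-deoxy cation has no C3 substituent, so the 2,4-trans/cis ratio and the C6/C5 ratio are left to the substrate.
- The usual remedies (free 7-OH, large excess of nucleophile) make the first problem worse and waste the more valuable half.

**Alternative 2:** The same three bonds as the chosen key step, but with 4-(benzyloxy)styrene A2 as the 2π partner, which would deliver the whole protected skeleton in one operation. The endo transition state puts the styrene aryl group cis to the C4 aryl group and would give A3, the C2 epimer of 25. There is no acid-free way to invert C2, no auxiliary to choose the face, and styrenes are poor partners for quinone methides generated under anionic conditions. The chosen plan pays one extra step and gains both the trans relationship and absolute control.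

**Alternative 3:** Dearomatization. The lower heterocycle would be carried as a flat, acid-proof flavonol (dimer A4, built on ring A after a Friedel–Crafts union of 7 with acetophenone 1) and hydrogenated at the end, giving the all-cis triad by syn delivery of hydrogen. The face of the flavonol is not influenced by the remote upper unit, so heterogeneous catalysts (Pd/C, PtO2) would give 27 and its lower-unit diastereomer A5 without preference. Enantioselective homogeneous hydrogenation is established for flavones (for example with Ru(cod)(2-methylallyl)2 and a chiral N-heterocyclic carbene ligand) but not for 3-oxygenated, tetrasubstituted ones, and the benzylic C4–O bond is at risk of over-reduction. The chosen plan sets C2 with a known catalytic reaction and relays C3 and C4 from it.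

Key step: step 12

Remark (assumption on the chemistry): the sense of induction of the two external chiral controllers, (R)-t-BuPyOx in step 3 and the (1S,2R)-2-phenylcyclohexyl group of 18 in step 12, is assigned from the usual face-selection models for these reagent classes; each controller is available in both mirror-image forms.

## Route

Step 1
Reactants: 1 1-(2,3,4-trihydroxyphenyl)ethanone
Product: 2 1-[3,4-bis(benzyloxy)-2-hydroxyphenyl]ethanone
Conditions: BnBr (2.1 equiv), K2CO3, DMF, 20 °C
Reagents that add atoms: benzyl bromide, BrCc1ccccc1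
Why: Williamson etherification; the 2-hydroxyl is held in a hydrogen bond to the acetyl carbonyl and is the least nucleophilic, so the 3- and 4-phenols are alkylated first.

Step 2
Reactants: 2 1-[3,4-bis(benzyloxy)-2-hydroxyphenyl]ethanone
Product: 4 7,8-bis(benzyloxy)-4H-chromen-4-one, via enaminone 3 (not isolated)
Conditions: Me2NCH(OMe)2, toluene, 100 °C; then conc. HCl, CH2Cl2, 20 °C
Reagents that add atoms: N,N-dimethylformamide dimethyl acetal, COC(OC)N(C)C
Why: Condensation of the methyl ketone with the formamide acetal gives enaminone 3; acid-promoted attack of the phenol and loss of dimethylamine closes the pyranone ring (standard chromone synthesis).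

Step 3
Reactants: 4 7,8-bis(benzyloxy)-4H-chromen-4-one; 5 [4-(benzyloxy)phenyl]boronic acid
Product: 6 (2S)-7,8-bis(benzyloxy)-2-[4-(benzyloxy)phenyl]chroman-4-one
Conditions: Pd(OCOCF3)2 (5 mol %), (R)-t-BuPyOx (6 mol %), NH4PF6, H2O, ClCH2CH2Cl, 60 °C
Reagents that add atoms: none
Why: Palladium-catalysed asymmetric conjugate addition of an arylboronic acid to a chromone; the ligand-bound aryl–palladium species inserts C2=C3 on one enantioface and the palladium enolate is protonated, which sets C2 (2α-aryl, S). The catalyst stays divalent palladium throughout, so the aryl benzyl ethers are not touched.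

Step 4
Reactants: 6 (2S)-7,8-bis(benzyloxy)-2-[4-(benzyloxy)phenyl]chroman-4-one
Product: 7 (2S,4S)-7,8-bis(benzyloxy)-2-[4-(benzyloxy)phenyl]chroman-4-ol
Conditions: NaBH4, THF–MeOH, 0 °C
Reagents that add atoms: none
Why: Borohydride reduction; axial hydride attack on the half-chair with equatorial aryl group should give the 2,4-cis alcohol. The C4 configuration is of no consequence because the center is removed in step 5.

Step 5
Reactants: 7 (2S,4S)-7,8-bis(benzyloxy)-2-[4-(benzyloxy)phenyl]chroman-4-ol
Product: 8 (2S)-7,8-bis(benzyloxy)-2-[4-(benzyloxy)phenyl]-2H-chromene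
Conditions: Burgess reagent, toluene, 60 °C
Reagents that add atoms: none
Why: Dehydration through the sulfamate ester gives the conjugated C3=C4 double bond. The medium is not acidic, so the electron-rich flavene should not dimerize, and C2 is not involved.

Step 6
Reactants: 8 (2S)-7,8-bis(benzyloxy)-2-[4-(benzyloxy)phenyl]-2H-chromene
Product: 11 (2R,3R,4R)-7,8-bis(benzyloxy)-2-[4-(benzyloxy)phenyl]chromane-3,4-diol, via trans-iodoacetate 9 (not isolated), via cis-hydroxyacetate 10 (not isolated)
Conditions: I2 (1.05 equiv), AgOAc (2.2 equiv), AcOH, 20 °C, dark; then AcOH–H2O, 20 to 45 °C; then K2CO3, MeOH, 20 °C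
Reagents that add atoms: silver acetate, [Ag+].CC([O-])=O
Why: Woodward cis-hydroxylation: the iodonium ion forms at C3 on the β face, away from the 2α-aryl group, and acetate opens it at benzylic C4 to give 9; silver-assisted loss of iodide with backside participation of the C4 acetate inverts C3 and gives a cis-fused acetoxonium ion on the α face, which water opens at the acyl carbon to give 10. Both new C–O bonds therefore lie on the face of the aryl group (3α,4α), the face that OsO4 would not reach; methanolysis then frees diol 11.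

Step 7
Reactants: 11 (2R,3R,4R)-7,8-bis(benzyloxy)-2-[4-(benzyloxy)phenyl]chromane-3,4-diol
Product: 12 7,8-bis(benzyloxy)-2α-[4-(benzyloxy)phenyl]-3α,4α-bis(tert-butyldimethylsilyloxy)chromane
Conditions: TBSOTf (2.5 equiv), 2,6-lutidine, CH2Cl2, 0 to 20 °C
Reagents that add atoms: tert-butyldimethylsilyl trifluoromethanesulfonate, CC(C)(C)[Si](C)(C)OS(=O)(=O)C(F)(F)F
Why: Silylation with a silyl triflate under buffered conditions covers both the axial C3 and the benzylic C4 hydroxyl without ionizing C4–O. The bis-silyl ether is inert to organolithium reagents and is removed later by fluoride, not acid.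

Step 8
Reactants: 12 7,8-bis(benzyloxy)-2α-[4-(benzyloxy)phenyl]-3α,4α-bis(tert-butyldimethylsilyloxy)chromane
Product: 13 6-bromo-7,8-bis(benzyloxy)-2α-[4-(benzyloxy)phenyl]-3α,4α-bis(tert-butyldimethylsilyloxy)chromane
Conditions: NBS (1.02 equiv), MeCN, 0 °C, dark
Reagents that add atoms: N-bromosuccinimide, O=C1CCC(=O)N1Br
Why: Electrophilic aromatic bromination; C6 is ortho to O7 and para to O1 and is the most activated open position. C5 is para only to the twisted middle alkoxy group at C8 and is shielded by the C4 silyloxy group, and the mono-oxygenated ring B is less reactive.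

Step 9
Reactants: 14 2,3,4-trihydroxybenzaldehyde
Product: 15 3,4-bis(benzyloxy)-2-hydroxybenzaldehyde
Conditions: BnBr (2.1 equiv), K2CO3, DMF, 20 °C
Reagents that add atoms: benzyl bromide, BrCc1ccccc1
Why: Williamson etherification; as in step 1, the 2-hydroxyl is hydrogen-bonded to the formyl group and reacts last.

Step 10
Reactants: 15 3,4-bis(benzyloxy)-2-hydroxybenzaldehyde
Product: 16 2,3-bis(benzyloxy)-6-formylphenyl tert-butyl carbonate
Conditions: Boc2O, i-Pr2NEt, DMAP (cat.), THF, 20 °C
Reagents that add atoms: di-tert-butyl dicarbonate, CC(C)(C)OC(=O)OC(=O)OC(C)(C)C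
Why: DMAP-catalysed acylation of the phenol gives the ortho-O-Boc aldehyde, the latent ortho-quinone methide of step 12.

Step 11
Reactants: 17 (1S,2R)-2-phenylcyclohexan-1-ol
Product: 18 (1S,2R)-2-phenylcyclohexyl vinyl ether
Conditions: Pd(OCOCF3)2 (1 mol %), 4,7-diphenyl-1,10-phenanthroline, Et3N, butyl vinyl ether (solvent), 75 °C
Reagents that add atoms: butyl vinyl ether, C=COCCCC
Why: Palladium-catalysed transfer vinylation of a secondary alcohol; the C–O bond of the carbinol is not broken, so both stereocenters of the auxiliary are kept.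

Step 12
Reactants: 13 6-bromo-7,8-bis(benzyloxy)-2α-[4-(benzyloxy)phenyl]-3α,4α-bis(tert-butyldimethylsilyloxy)chromane; 16 2,3-bis(benzyloxy)-6-formylphenyl tert-butyl carbonate; 18 (1S,2R)-2-phenylcyclohexyl vinyl ether
Product: 22 upper 7,8-bis(benzyloxy)-2β-[(1S,2R)-2-phenylcyclohexyloxy]chroman-4-yl unit bonded through C4 (4β-aryl) to C6 of the lower unit of 12, via aryllithium 19 (not isolated), via benzylic carbonate 20 (not isolated), via ortho-quinone methide 21 (not isolated)
Conditions: 13, t-BuLi (2.0 equiv), Et2O, −78 °C; then 16 and 18 (3 equiv) in toluene, −78 °C; then MgBr2·OEt2, −78 to 20 °C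
Reagents that add atoms: none
Why: Bromine–lithium exchange gives 19, which adds to the aldehyde of 16; the resulting alkoxide takes the Boc group from the neighbouring phenol oxygen through a six-membered transition state (20, present as its magnesium phenoxide after addition of MgBr2), and on warming the phenoxide expels tert-butyl carbonate in a 1,4-elimination to give the (E)-ortho-quinone methide 21. 21 is trapped by enol ether 18 in an inverse-electron-demand hetero-Diels–Alder reaction, so ring C of the upper unit is closed by a concerted, asynchronous [4+2] cycloaddition that forms O1–C2 and C3–C4 together. The closest known reaction type is the three-component synthesis of 2-alkoxychromans from ortho-O-Boc salicylaldehydes, organolithium or Grignard reagents and vinyl ethers, including its diastereoselective form with 2-phenylcyclohexyl vinyl ethers. C4 is controlled by the auxiliary: in the s-trans enol ether the phenyl group covers the Si face of the oxygen-bearing vinyl carbon, 21 adds to the Re face, and with the aryl group on the outside of the (E)-methide this places the lower-unit aryl group β at C4. C2 is controlled by the endo rule (alkoxy group under the heterodiene), which puts the alkoxy group cis to the C4 aryl group (2β); this center is only a relay and is replaced in step 13. The step needs addition of 19 to the aldehyde and not to the carbonate carbonyl, which the much higher electrophilicity of the aldehyde at −78 °C should secure, and capture of 21 by 18 before tert-butoxide or a second molecule of 21 can add, which the excess of electron-rich enol ether and the slow release of 21 should secure. The position on the lower unit is fixed by the bromine atom of 13, and no acid is present, so the silylated benzylic C4–O bond of the lower unit is not ionized.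

Step 13
Reactants: 22 cycloadduct (2β-alkoxy acetal); 23 potassium [4-(benzyloxy)phenyl]trifluoroborate
Product: 25 hexa-O-benzyl-3,4-bis-O-(tert-butyldimethylsilyl) derivative of the target (upper unit 2α-aryl and 4β-aryl), via oxocarbenium ion 24 (not isolated)
Conditions: 23 (2 equiv), BF3·OEt2 (3 equiv), MeCN–CH2Cl2, −40 to 0 °C
Reagents that add atoms: none
Why: Lewis acid-mediated coupling of an aryltrifluoroborate with an O,O-acetal: BF3 binds the more basic exocyclic alkoxy oxygen, its departure gives the ring oxocarbenium ion 24, and the electron-rich aryl group is transferred from boron by ipso attack. In 24 the C4 aryl group stands pseudoaxial to avoid the peri hydrogen at C5 and covers the β face of C2, so the new aryl group should enter on the α face and give the 2,4-trans flavan; alcohol 17 is recovered.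

Step 14
Reactants: 25 hexa-O-benzyl-3,4-bis-O-(tert-butyldimethylsilyl) derivative of the target
Product: 26 hexa-O-benzyl derivative of the target (free lower 3,4-diol)
Conditions: Bu4NF, AcOH, THF, 0 to 40 °C
Reagents that add atoms: none
Why: Fluoride-mediated cleavage of both silyl ethers. The medium is buffered and all phenols are still benzylated, so neither acid ionization nor quinone methide formation at lower C4 is open; no stereocenter is touched.

Step 15
Reactants: 26 hexa-O-benzyl derivative of the target
Product: 27 (2R,3R,4R)-6-[(2S,4S)-7,8-dihydroxy-2-(4-hydroxyphenyl)chroman-4-yl]-2-(4-hydroxyphenyl)chromane-3,4,7,8-tetrol (CNP0209379.1)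
Conditions: H2 (1 atm), Pd(OH)2/C, THF–MeOH, 20 °C; filtration and evaporation under argon
Reagents that add atoms: none
Why: Hydrogenolysis of six aryl benzyl ethers under neutral conditions; these should cleave faster than the benzylic C4–OH and the ring C2–O1 bonds, and the work-up needs no acid or base.

## Compound list

1 | 1-(2,3,4-trihydroxyphenyl)ethanone | CC(=O)c1ccc(O)c(O)c1O | starting material
2 | 1-[3,4-bis(benzyloxy)-2-hydroxyphenyl]ethanone | CC(=O)c1ccc(OCc2ccccc2)c(OCc2ccccc2)c1O | intermediate
3 | (E)-1-[3,4-bis(benzyloxy)-2-hydroxyphenyl]-3-(dimethylamino)prop-2-en-1-one | CN(C)/C=C/C(=O)c1ccc(OCc2ccccc2)c(OCc2ccccc2)c1O | intermediate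
4 | 7,8-bis(benzyloxy)-4H-chromen-4-one | O=c1ccoc2c1ccc(OCc1ccccc1)c2OCc1ccccc1 | intermediate
5 | [4-(benzyloxy)phenyl]boronic acid | OB(O)c1ccc(OCc2ccccc2)cc1 | starting material
6 | (2S)-7,8-bis(benzyloxy)-2-[4-(benzyloxy)phenyl]chroman-4-one | O=C1C[C@@H](c2ccc(OCc3ccccc3)cc2)Oc2c1ccc(OCc1ccccc1)c2OCc1ccccc1 | intermediate
7 | (2S,4S)-7,8-bis(benzyloxy)-2-[4-(benzyloxy)phenyl]chroman-4-ol (2,4-cis) | c1cc2c(c(OCc3ccccc3)c1OCc1ccccc1)O[C@H](c1ccc(OCc3ccccc3)cc1)C[C@@H]2O | intermediate
8 | (2S)-7,8-bis(benzyloxy)-2-[4-(benzyloxy)phenyl]-2H-chromene | c1cc2c(c(OCc3ccccc3)c1OCc1ccccc1)O[C@H](c1ccc(OCc3ccccc3)cc1)C=C2 | intermediate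
9 | 7,8-bis(benzyloxy)-2α-[4-(benzyloxy)phenyl]-3β-iodochroman-4α-yl acetate | c1cc2c(c(OCc3ccccc3)c1OCc1ccccc1)O[C@H](c1ccc(OCc3ccccc3)cc1)[C@@H](I)[C@@H]2OC(C)=O | intermediate
10 | 7,8-bis(benzyloxy)-2α-[4-(benzyloxy)phenyl]-4α-hydroxychroman-3α-yl acetate (the 4-acetate regioisomer converges on 11) | c1cc2c(c(OCc3ccccc3)c1OCc1ccccc1)O[C@H](c1ccc(OCc3ccccc3)cc1)[C@H](OC(C)=O)[C@@H]2O | intermediate
11 | (2R,3R,4R)-7,8-bis(benzyloxy)-2-[4-(benzyloxy)phenyl]chromane-3,4-diol (2,3-cis-3,4-cis) | c1cc2c(c(OCc3ccccc3)c1OCc1ccccc1)O[C@H](c1ccc(OCc3ccccc3)cc1)[C@H](O)[C@@H]2O | intermediate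
12 | 7,8-bis(benzyloxy)-2α-[4-(benzyloxy)phenyl]-3α,4α-bis(tert-butyldimethylsilyloxy)chromane | c1cc2c(c(OCc3ccccc3)c1OCc1ccccc1)O[C@H](c1ccc(OCc3ccccc3)cc1)[C@H](O[Si](C)(C)C(C)(C)C)[C@@H]2O[Si](C)(C)C(C)(C)C | intermediate
13 | 6-bromo derivative of 12 | Brc1cc2c(c(OCc3ccccc3)c1OCc1ccccc1)O[C@H](c1ccc(OCc3ccccc3)cc1)[C@H](O[Si](C)(C)C(C)(C)C)[C@@H]2O[Si](C)(C)C(C)(C)C | intermediate
14 | 2,3,4-trihydroxybenzaldehyde | O=Cc1ccc(O)c(O)c1O | starting material
15 | 3,4-bis(benzyloxy)-2-hydroxybenzaldehyde | O=Cc1ccc(OCc2ccccc2)c(OCc2ccccc2)c1O | intermediate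
16 | 2,3-bis(benzyloxy)-6-formylphenyl tert-butyl carbonate | O=Cc1ccc(OCc2ccccc2)c(OCc2ccccc2)c1OC(=O)OC(C)(C)C | intermediate
17 | (1S,2R)-2-phenylcyclohexan-1-ol (trans) | O[C@H]1CCCC[C@@H]1c1ccccc1 | starting material
18 | (1S,2R)-2-phenylcyclohexyl vinyl ether | C=CO[C@H]1CCCC[C@@H]1c1ccccc1 | intermediate
19 | 6-lithio derivative of 12 (aryllithium) | [Li]c1cc2c(c(OCc3ccccc3)c1OCc1ccccc1)O[C@H](c1ccc(OCc3ccccc3)cc1)[C@H](O[Si](C)(C)C(C)(C)C)[C@@H]2O[Si](C)(C)C(C)(C)C | intermediate
20 | tert-butyl carbonate of the diarylmethanol from 19 and 16, phenol form, both epimers at the carbinol carbon | CC(C)(C)OC(=O)OC(c1ccc(OCc2ccccc2)c(OCc2ccccc2)c1O)c1cc2c(c(OCc3ccccc3)c1OCc1ccccc1)O[C@H](c1ccc(OCc3ccccc3)cc1)[C@H](O[Si](C)(C)C(C)(C)C)[C@@H]2O[Si](C)(C)C(C)(C)C | intermediate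
21 | (E)-6-(arylmethylidene)-2,3-bis(benzyloxy)cyclohexa-2,4-dien-1-one, aryl = C6 of the lower unit of 12 (ortho-quinone methide) | O=C1C(OCc2ccccc2)=C(OCc2ccccc2)C=C/C1=C\c1cc2c(c(OCc3ccccc3)c1OCc1ccccc1)O[C@H](c1ccc(OCc3ccccc3)cc1)[C@H](O[Si](C)(C)C(C)(C)C)[C@@H]2O[Si](C)(C)C(C)(C)C | intermediate
22 | cycloadduct: 7,8-bis(benzyloxy)-2β-[(1S,2R)-2-phenylcyclohexyloxy]chromane bearing at C4 (β) the C6 of the lower unit of 12 (2,4-cis acetal) | c1ccccc1[C@H]1CCCC[C@@H]1O[C@H]1C[C@@H](c2cc3c(c(OCc4ccccc4)c2OCc2ccccc2)O[C@H](c2ccc(OCc4ccccc4)cc2)[C@H](O[Si](C)(C)C(C)(C)C)[C@@H]3O[Si](C)(C)C(C)(C)C)c2ccc(OCc3ccccc3)c(OCc3ccccc3)c2O1 | intermediate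
23 | potassium [4-(benzyloxy)phenyl]trifluoroborate | [K+].F[B-](F)(F)c1ccc(OCc2ccccc2)cc1 | starting material
24 | 4β-aryl-7,8-bis(benzyloxy)-3,4-dihydrochromenylium ion (oxocarbenium ion from 22) | [O+]1=CC[C@@H](c2cc3c(c(OCc4ccccc4)c2OCc2ccccc2)O[C@H](c2ccc(OCc4ccccc4)cc2)[C@H](O[Si](C)(C)C(C)(C)C)[C@@H]3O[Si](C)(C)C(C)(C)C)c2ccc(OCc3ccccc3)c(OCc3ccccc3)c21 | intermediate
25 | hexa-O-benzyl-3,4-bis-O-(tert-butyldimethylsilyl) derivative of the target (upper unit 2α-aryl and 4β-aryl) | C(c1ccccc1)Oc1ccc(cc1)[C@@H]1C[C@@H](c2cc3c(c(OCc4ccccc4)c2OCc2ccccc2)O[C@H](c2ccc(OCc4ccccc4)cc2)[C@H](O[Si](C)(C)C(C)(C)C)[C@@H]3O[Si](C)(C)C(C)(C)C)c2ccc(OCc3ccccc3)c(OCc3ccccc3)c2O1 | intermediate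
26 | hexa-O-benzyl derivative of the target | C(c1ccccc1)Oc1ccc(cc1)[C@@H]1C[C@@H](c2cc3c(c(OCc4ccccc4)c2OCc2ccccc2)O[C@H](c2ccc(OCc4ccccc4)cc2)[C@H](O)[C@@H]3O)c2ccc(OCc3ccccc3)c(OCc3ccccc3)c2O1 | intermediate
27 | (2R,3R,4R)-6-[(2S,4S)-7,8-dihydroxy-2-(4-hydroxyphenyl)chroman-4-yl]-2-(4-hydroxyphenyl)chromane-3,4,7,8-tetrol | Oc1ccc([C@@H]2C[C@@H](c3cc4c(c(O)c3O)O[C@H](c3ccc(O)cc3)[C@H](O)[C@@H]4O)c3ccc(O)c(O)c3O2)cc1 | target

## Step count and least certain steps

Total step count: 15. Longest linear sequence: 12 (steps 1 to 8, then 12 to 15). Steps 9 to 11 are side branches.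

**Step 12 (key step).** The most likely failures are incomplete facial discrimination by the auxiliary when the quinone methide carries a bulky, ortho-substituted aryl group, and loss of 21 to self-addition or tert-butoxide addition before the cycloaddition. The sense of induction is also taken from a model (see the remark). Fallback, from 13 to 25 with known chemistry and no quinone methide:
- Bromine–lithium exchange on 13 and quenching with 2-isopropoxy-4,4,5,5-tetramethyl-1,3,2-dioxaborolane gives the pinacol boronate F1.
- Rhodium-catalysed asymmetric 1,4-addition of F1 (Rh(acac)(C2H4)2, (S)-Segphos, dioxane–water, 60 °C) to 7,8-bis(benzyloxy)coumarin F2, made from 7,8-dihydroxycoumarin with BnBr and K2CO3, gives the 4β-aryl-3,4-dihydrocoumarin F4.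
- F4 is carried through the hydroxy ketone F5 and the carbinol F6 to 25 as described under step 13.

**Step 13.** Ionization may take the ring C–O bond and not the exocyclic one (ring opening), the aryl group may add in part syn to the C4 aryl group, and BF3 may loosen the silyl ethers or ionize lower C4–O if the temperature rises. Fallback, from 22 to 25, which sets C2 by a reagent-controlled reduction and an invertive ring closure:
- Mild hydrolysis of the acetal (PPTS, acetone–water) gives the lactol F3 and returns 17.
- Oxidation with Ag2CO3 on Celite gives the 4β-aryl-3,4-dihydrocoumarin F4.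
- One equivalent of 4-(benzyloxy)phenyllithium at −78 °C gives the ring-opened 2-hydroxyaryl ketone F5.
- Corey–Bakshi–Shibata reduction with (S)-2-methyl-CBS-oxazaborolidine and BH3·SMe2 gives the (R)-benzylic alcohol F6.
- Mitsunobu cyclization (PPh3, DIAD) closes O1–C2 with inversion and gives 25.

**Step 6.** The acetoxonium ion sits next to a strongly stabilized benzylic position, so it may open at C4 and not at the acyl carbon; this would scramble C4 while C3 stays correct. Ring A may also be iodinated by the silver/iodine reagent. Fallback, from 10 to 11, which sets C4 by hydride and not by the acetoxonium ion: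
- 10 is isolated as the mixture of C4 epimers and oxidized with Dess–Martin periodinane to the 2,3-cis 3-acetoxyflavan-4-one F7.
- NaBH4 at −40 °C, with hydride adding from the β face opposite the aryl and acetoxy groups, gives 10 as the single 4α epimer, which is methanolysed to 11.

**Step 15.** Once O7 is a free phenol the lower C4–OH is an electron-rich benzylic alcohol, and over-reduction by C–O hydrogenolysis may compete with the last debenzylations. Fallback, from 25 to 27, reversing the order of deprotection:
- Hydrogenolysis of 25 with the silyl groups still in place gives the hexaphenol bis-silyl ether F8, in which the C4–O bond is shielded.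
- Et3N·3HF in MeCN at 20 °C then removes both silyl groups and gives 27.

**Step 3.** The chromone is electron-rich and may insert slowly, which would allow protodeboronation of 5 and erosion of the enantiomeric purity. Fallback, from 2 to 7, which sets C2 by hydrogenation and not by C–C bond formation:
- Claisen–Schmidt condensation of 2 with 4-(benzyloxy)benzaldehyde (KOH, EtOH) gives the chalcone F9.
- I2 (cat.) in DMSO at 120 °C gives the flavone F10.
- Enantioselective hydrogenation (Ru(cod)(2-methylallyl)2, (R,R)-SINpEt·HBF4, KOt-Bu, H2) gives the flavan-4-ol 7; either C4 epimer serves, because step 5 removes that center.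

## Further compounds

F1 | step 12 | pinacol boronate of the lower unit (6-(4,4,5,5-tetramethyl-1,3,2-dioxaborolan-2-yl) derivative of 12) | CC1(C)OB(OC1(C)C)c1cc2c(c(OCc3ccccc3)c1OCc1ccccc1)O[C@H](c1ccc(OCc3ccccc3)cc1)[C@H](O[Si](C)(C)C(C)(C)C)[C@@H]2O[Si](C)(C)C(C)(C)C
F2 | step 12 | 7,8-bis(benzyloxy)-2H-chromen-2-one | O=c1ccc2ccc(OCc3ccccc3)c(OCc3ccccc3)c2o1
F3 | step 13 | 4β-aryl-7,8-bis(benzyloxy)chroman-2-ol (lactol, both anomers), aryl = C6 of the lower unit of 12 | OC1C[C@@H](c2cc3c(c(OCc4ccccc4)c2OCc2ccccc2)O[C@H](c2ccc(OCc4ccccc4)cc2)[C@H](O[Si](C)(C)C(C)(C)C)[C@@H]3O[Si](C)(C)C(C)(C)C)c2ccc(OCc3ccccc3)c(OCc3ccccc3)c2O1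
F4 | step 13 | 4β-aryl-7,8-bis(benzyloxy)chroman-2-one (3,4-dihydrocoumarin) | O=C1C[C@@H](c2cc3c(c(OCc4ccccc4)c2OCc2ccccc2)O[C@H](c2ccc(OCc4ccccc4)cc2)[C@H](O[Si](C)(C)C(C)(C)C)[C@@H]3O[Si](C)(C)C(C)(C)C)c2ccc(OCc3ccccc3)c(OCc3ccccc3)c2O1
F5 | step 13 | 3-aryl-3-[3,4-bis(benzyloxy)-2-hydroxyphenyl]-1-[4-(benzyloxy)phenyl]propan-1-one | O=C(c1ccc(OCc2ccccc2)cc1)C[C@@H](c1cc2c(c(OCc3ccccc3)c1OCc1ccccc1)O[C@H](c1ccc(OCc3ccccc3)cc1)[C@H](O[Si](C)(C)C(C)(C)C)[C@@H]2O[Si](C)(C)C(C)(C)C)c1ccc(OCc2ccccc2)c(OCc2ccccc2)c1O
F6 | step 13 | (1R)-3-aryl-3-[3,4-bis(benzyloxy)-2-hydroxyphenyl]-1-[4-(benzyloxy)phenyl]propan-1-ol | C(c1ccccc1)Oc1ccc(cc1)[C@H](O)C[C@@H](c1cc2c(c(OCc3ccccc3)c1OCc1ccccc1)O[C@H](c1ccc(OCc3ccccc3)cc1)[C@H](O[Si](C)(C)C(C)(C)C)[C@@H]2O[Si](C)(C)C(C)(C)C)c1ccc(OCc2ccccc2)c(OCc2ccccc2)c1O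
F7 | step 6 | 7,8-bis(benzyloxy)-2α-[4-(benzyloxy)phenyl]-4-oxochroman-3α-yl acetate (2,3-cis) | c1cc2c(c(OCc3ccccc3)c1OCc1ccccc1)O[C@H](c1ccc(OCc3ccccc3)cc1)[C@H](OC(C)=O)C2=O
F8 | step 15 | 3,4-bis-O-(tert-butyldimethylsilyl) derivative of the target (six free phenols) | Oc1ccc(cc1)[C@@H]1C[C@@H](c2cc3c(c(O)c2O)O[C@H](c2ccc(O)cc2)[C@H](O[Si](C)(C)C(C)(C)C)[C@@H]3O[Si](C)(C)C(C)(C)C)c2ccc(O)c(O)c2O1
F9 | step 3 | (E)-1-[3,4-bis(benzyloxy)-2-hydroxyphenyl]-3-[4-(benzyloxy)phenyl]prop-2-en-1-one | O=C(/C=C/c1ccc(OCc2ccccc2)cc1)c1ccc(OCc2ccccc2)c(OCc2ccccc2)c1O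
F10 | step 3 | 7,8-bis(benzyloxy)-2-[4-(benzyloxy)phenyl]-4H-chromen-4-one | O=c1cc(-c2ccc(OCc3ccccc3)cc2)oc2c1ccc(OCc1ccccc1)c2OCc1ccccc1
A1 | alternative 1 | (2S,4S)-7,8-bis(benzyloxy)-2-[4-(benzyloxy)phenyl]chroman-4-yl acetate | c1cc2c(c(OCc3ccccc3)c1OCc1ccccc1)O[C@H](c1ccc(OCc3ccccc3)cc1)C[C@@H]2OC(C)=O
A2 | alternative 2 | 1-(benzyloxy)-4-ethenylbenzene | C=Cc1ccc(OCc2ccccc2)cc1
A3 | alternative 2 | C2 epimer of 25 (upper unit 2β-aryl and 4β-aryl, 2,4-cis) | C(c1ccccc1)Oc1ccc(cc1)[C@H]1C[C@@H](c2cc3c(c(OCc4ccccc4)c2OCc2ccccc2)O[C@H](c2ccc(OCc4ccccc4)cc2)[C@H](O[Si](C)(C)C(C)(C)C)[C@@H]3O[Si](C)(C)C(C)(C)C)c2ccc(OCc3ccccc3)c(OCc3ccccc3)c2O1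
A4 | alternative 3 | 6-[(2S,4β)-7,8-bis(benzyloxy)-2-[4-(benzyloxy)phenyl]chroman-4-yl]-7,8-bis(benzyloxy)-2-[4-(benzyloxy)phenyl]-3-hydroxy-4H-chromen-4-one | C(c1ccccc1)Oc1ccc(cc1)[C@@H]1C[C@@H](c2cc3c(c(OCc4ccccc4)c2OCc2ccccc2)oc(-c2ccc(OCc4ccccc4)cc2)c(O)c3=O)c2ccc(OCc3ccccc3)c(OCc3ccccc3)c2O1
A5 | alternative 3 | diastereomer of the target with the lower unit (2S,3S,4S) | Oc1ccc([C@@H]2C[C@@H](c3cc4c(c(O)c3O)O[C@@H](c3ccc(O)cc3)[C@@H](O)[C@H]4O)c3ccc(O)c(O)c3O2)cc1
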